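## Structural features

The target 16 is a cyclopent-2-en-1-one. In the locants used for discussion the ring runs C1 (tertiary carbinol), C2 (ketone), C3=C4 (alkene) and C5 (acetoxy-bearing CH), and C1 also carries the side chain C1' (acetoxy-bearing CH) followed by an unbranched tetradecyl group. Three stereocentres stand in a row, C5 (R), C1 (S) and C1' (S), with the fully substituted C1 in the middle; the ring hydroxyl is trans to the ring acetoxy group and the side chain is cis to it. The fragile parts are the γ-acyloxy enone, a Michael acceptor that tolerates neither strong base nor nucleophiles, and the tertiary α-ketol flanked by two esters, which is open to acetyl migration, α-ketol shift and retro-aldol cleavage once an ester is lost. The real difficulty is the stereotriad around the quaternary carbinol, and after it the need to tell two alkenes apart late in the route. C5 and C1' are the same kind of carbon, an acetoxy-bearing CH bonded to C1, and they have mirror-image configurations. A bond between C4 and C2' therefore turns the three stereocentres into an achiral meso ring, a 2-acyl-2-hydroxycyclopent-4-ene-1,3-diyl diacetate, and the key step runs this relation forwards by ring opening. Mapping the centres through that operation shows that the meso ring must carry the hydroxyl on the same face as both acetoxy groups, with the acryloyl group on the other face; the isomer with the hydroxyl trans to the acetoxy groups would lead to the C1 epimer of 16.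

## Logic of the disconnections

16 from 12: the C2'–C3' single bond is traced back to the E alkene that cross-metathesis leaves, while C3=C4 must survive. Diimide and hydrogenation catalysts reduce a strained, electron-poor ring alkene at least as readily as a hindered chain alkene. The enone is therefore taken out of play for one step by a reversible C4–S bond (13), the chain is saturated (14), and the enone is returned by oxidation and elimination (15). This adds two steps and removes the chemoselectivity gamble.

12 from 10 and 11: the two C=C bonds C3=C4 and C2'=C3' are cut and C4 is joined to C2'. This closes the meso cyclopentene 10, in which C5 and C1' are mirror-image ring carbons, and it releases the chain as 11. Three stereocentres become an achiral array that already holds both acetates and the free tertiary hydroxyl. The forward step must open a weakly strained ring, choose between two enantiotopic alkene carbons, and close onto the acryloyl group. It also fixes the requirement that 10 is the all-cis isomer.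

10 from 9, 8 and 7: the acryloyl group is traced back to a 1-methoxyallenyl group and the acetates to silyl ethers. A vinyl ketone next to free or silylated carbinols would not survive fluoride, base or acylation catalysts (retro-aldol, oxa-Michael addition, polymerisation). The acyl group therefore stays masked until both acetates are in place, and the last step before the key step must be a mild acid hydrolysis.

7 from 5 and 6: the bond between the ring carbon and the acyl carbon is cut. This leaves a meso ketone flanked by two cis silyloxy groups and an acryloyl anion equivalent. A nucleophile can only enter anti to both silyloxy groups, so the hydroxyl is placed cis to them by the substrate alone. Ring-contraction or hydride-delivery routes to such triols tend instead to place the secondary oxygens trans to the tertiary one, which is the wrong meso isomer. The demand is that addition outruns enolisation of a β,γ-unsaturated ketone.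

5 from 4 and 3: the carbonyl is traced back to an exocyclic isopropylidene group, cut by ozonolysis, and the silyl ethers to a diol. The forward step has to distinguish the electron-rich tetrasubstituted alkene from the ring alkene.

3 from 1: the two C–O bonds are cut together. Singlet oxygen adds across the ring diene of the fulvene and the bicyclic peroxide 2 guarantees the cis relation of the two carbinols. The demand is reduction of 2 before it rearranges.

## Other disconnections considered

Alternative 1: the cut is the C4–C5 bond. Forward, Et2Zn opens the cyclopropanol of the aldehyde A2 to a zinc homoenolate (ketone at C2, zinc on C4), which adds to the aldehyde carbon C5 and closes the ring to the spiro hydroxy ketone A1.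
- In its favour: C1 and C1' are tied in an acetonide and can be set beforehand, the closure is intramolecular, and the reaction types have precedent. On that last point the alternative is better than the chosen plan.
- Against it here: the C5 carbinol is created in the key step next to a quaternary centre, and whether its hydroxyl comes out trans to the C1 oxygen depends on a chelation balance that cannot be predicted. Zinc homoenolates are sluggish toward hindered aldehydes. A1 is a saturated β-hydroxy ketone, so C3=C4 must still be introduced by a dehydrogenation, followed by acetonide removal and acetylation, before 16 is reached.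
- Comparison: structurally it makes one ring bond and one stereocentre where the chosen step makes two C=C bonds and fixes three centres. Mechanistically it is the safer step. In step economy it is poorer, because A2 needs a long acyclic synthesis and several steps follow A1.

Alternative 2: the cut is the C1–C5 bond. Forward, Et3N opens the hemiacetal of the Achmatowicz pyranone A4 to a (Z)-keto-enal, whose enediolate attacks the aldehyde carbon C5 through C1 and gives the dihydroxy enone A3.
- In its favour: the enone, the saturated chain and the right oxidation level are present at once, so no alkene has to be reduced selectively. Only desilylation and acetylation of two secondary hydroxyls separate A3 from 16. The reaction type is established for 4,5-dihydroxycyclopentenones. On step count and on precedent this alternative is better than the chosen plan.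
- Against it here: C1 and C5 are both created in a reversible aldol step. The trans or cis relation of the ring oxygens, and the relation of that pair to C1', then rest on thermodynamic preference and on 1,2-induction from one silyloxy centre, so diastereomer mixtures must be expected. The free γ-hydroxy enone A3 is exposed to the amine base, and C1' needs an asymmetric step of its own on the way to A4.
- Comparison: the chosen plan answers this weakness by storing the relative configuration in a meso ring built by face-selective reactions, so that only absolute control remains. It pays with an unprecedented key step and a longer endgame. If the aldol closure proved selective, Alternative 2 would be the more practical route.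

Alternative 3: the cut is the C2–C3 bond. Forward, the monovalent rhodium complex [Rh(dppe)]2(BF4)2 inserts into the aldehyde C–H bond of the 4-alkynal A6 and adds acyl and hydrogen across the alkyne, closing the enone A5.
- In its favour: no stereocentre is made or endangered in the key step, the enone is formed directly, the three oxygens arrive differentiated (acetonide, silyl ether), and the reaction class is known for 4-alkynals. On mechanistic security the alternative is better than the chosen plan, and on atom economy it is its equal.
- Against it here: A6 must already hold the whole stereotriad, including a quaternary α-alkoxy aldehyde, which means a long acyclic synthesis under reagent control. The aldehyde is neopentyl-like, so decarbonylation of the acyl rhodium hydride competes. The alkyne is terminal and propargylically oxygenated, outside the usual scope of internal alkynes.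
- Comparison: the closure forms one bond and no stereocentre, all stereocontrol is moved into the substrate synthesis, and the total step count would be higher. After A5, removal of both protecting groups and acetylation are still needed to reach 16.

Key step: step 8

Remarks on the chemistry:
- The precursor 10 is formulated as the (1R,2s,3S) isomer, with the hydroxyl cis to both acetoxy groups and the acryloyl group trans. This is the only meso isomer whose ring opening gives the configuration of 16; a wording with the hydroxyl trans to the acetoxy groups does not fit this structure and is not used.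
- Methoxyallene 6 is taken as a purchased reagent; otherwise it is made in one step from methyl propargyl ether with KOtBu.
- Which antipode of the chiral ligand in step 8 leads to 12 and not to its mirror image cannot be predicted. Both antipodes are accessible and the choice is left to a trial.

## Route

Step 1
Reactants: 1 6,6-dimethylfulvene
Product: 3 (1R,3S)-2-(propan-2-ylidene)cyclopent-4-ene-1,3-diol (meso cis diol), via endoperoxide 2 (not isolated)
Conditions: O2, hν (visible), tetraphenylporphyrin (cat.), CH2Cl2, −78 °C; then thiourea, MeOH, −78 to 0 °C
Reagents that add atoms: oxygen (as singlet oxygen), O=O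
Why: Sensitised photooxygenation gives singlet oxygen, which adds [4+2] across the ring diene and puts both oxygens on one face in the bicyclic peroxide 2; thiourea then cleaves only the O–O bond, so the two new carbinol centres are necessarily cis (meso), and the reduction is started cold because fulvene endoperoxides rearrange on warming.

Step 2
Reactants: 3 (1R,3S)-2-(propan-2-ylidene)cyclopent-4-ene-1,3-diol
Product: 4 (1R,3S)-1,3-bis(tert-butyldimethylsilyloxy)-2-(propan-2-ylidene)cyclopent-4-ene (meso)
Conditions: TBSCl, imidazole, DMF, 0 to 23 °C
Reagents that add atoms: tert-butyldimethylsilyl chloride, CC(C)(C)[Si](C)(C)Cl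
Why: Imidazole-promoted silylation of two secondary allylic alcohols; the bulky, base-stable ethers survive the organolithium step and later shield one face of the ring.

Step 3
Reactants: 4 (1R,3S)-1,3-bis(tert-butyldimethylsilyloxy)-2-(propan-2-ylidene)cyclopent-4-ene
Product: 5 (2R,5S)-2,5-bis(tert-butyldimethylsilyloxy)cyclopent-3-en-1-one (meso, cis)
Conditions: O3, CH2Cl2, −78 °C (Sudan Red 7B end point); then PPh3, −78 to 0 °C; used at once
Reagents that add atoms: ozone, [O-][O+]=O
Why: Ozonolysis with reductive work-up; the electrophilic oxidant takes the electron-rich tetrasubstituted exocyclic alkene well before the ring alkene, which is deactivated by two allylic silyloxy groups, and the neutral work-up spares the β,γ-unsaturated ketone from isomerisation.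

Step 4
Reactants: 5 (2R,5S)-2,5-bis(tert-butyldimethylsilyloxy)cyclopent-3-en-1-one; 6 methoxyallene (1-methoxypropa-1,2-diene)
Product: 7 (1s,2R,5S)-2,5-bis(tert-butyldimethylsilyloxy)-1-(1-methoxypropa-1,2-dien-1-yl)cyclopent-3-en-1-ol (meso, hydroxyl cis to both silyloxy groups)
Conditions: 6, n-BuLi, THF, −78 °C; then 5, −78 °C; aq. NH4Cl
Reagents that add atoms: none
Why: 1,2-Addition of α-lithiated methoxyallene, an acryloyl anion equivalent, to the ketone; the reagent can only approach anti to the two cis silyloxy groups (steric shielding, and Felkin–Anh attack anti to the C–O bonds), so the new hydroxyl is cis to both, and the low temperature lets addition outrun deprotonation.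

Step 5
Reactants: 7 (1s,2R,5S)-2,5-bis(tert-butyldimethylsilyloxy)-1-(1-methoxypropa-1,2-dien-1-yl)cyclopent-3-en-1-ol
Product: 8 (1R,2s,3S)-2-(1-methoxypropa-1,2-dien-1-yl)cyclopent-4-ene-1,2,3-triol (meso, all hydroxyls cis)
Conditions: TBAF, THF, 0 °C
Reagents that add atoms: none
Why: Fluoride-induced desilylation; the allenyl ether is stable to these basic conditions and, with no carbonyl group present yet, retro-aldol cleavage is not possible.

Step 6
Reactants: 8 (1R,2s,3S)-2-(1-methoxypropa-1,2-dien-1-yl)cyclopent-4-ene-1,2,3-triol
Product: 9 (1R,2s,3S)-2-hydroxy-2-(1-methoxypropa-1,2-dien-1-yl)cyclopent-4-ene-1,3-diyl diacetate (meso)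
Conditions: Ac2O, pyridine, DMAP (cat.), CH2Cl2, 0 °C
Reagents that add atoms: acetic anhydride, CC(=O)OC(C)=O
Why: Acylation of the two secondary allylic hydroxyls; the tertiary hydroxyl between them is too hindered to react at 0 °C, and the basic medium protects the acid-labile allenyl ether.

Step 7
Reactants: 9 (1R,2s,3S)-2-hydroxy-2-(1-methoxypropa-1,2-dien-1-yl)cyclopent-4-ene-1,3-diyl diacetate
Product: 10 (1R,2s,3S)-2-hydroxy-2-(prop-2-enoyl)cyclopent-4-ene-1,3-diyl diacetate (meso, hydroxyl cis to both acetoxy groups)
Conditions: aq. HCl (1 M), THF, 0 °C
Reagents that add atoms: water, O
Why: Hydrolysis of the allenyl enol ether: protonation at the central allene carbon gives a conjugated oxocarbenium ion, water adds and methanol is lost to unveil the vinyl ketone; the acetates survive brief cold dilute acid, and the enone appears only now, after all basic steps.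

Step 8
Reactants: 10 (1R,2s,3S)-2-hydroxy-2-(prop-2-enoyl)cyclopent-4-ene-1,3-diyl diacetate; 11 tetradec-1-ene
Product: 12 (4R,5S)-4-acetoxy-5-[(1S,2E)-1-acetoxypentadec-2-en-1-yl]-5-hydroxycyclopent-2-en-1-one
Conditions: RuCl2(L)(=CH-C6H4-2-OiPr) (5 mol%), 11 (5 equiv), CH2Cl2, 40 °C, argon sweep; L = 1,3-bis(2-isopropylphenyl)-4,5-diphenylimidazolidin-2-ylidene, (4R,5R) or (4S,5S)
Reagents that add atoms: none
Why: Proposed new method: the divalent ruthenium complex is released onto 11 to give the propagating alkylidene Ru=CH-C12H25, which adds [2+2] to the ring alkene of 10 and cycloreverts so that the chain carbon is bound to one former ring-alkene carbon (C2') and ruthenium remains as an alkylidene on the other (C4); that alkylidene closes onto the acryloyl group, C4 joining the internal carbon C3 and the terminal CH2 leaving as Ru=CH2, which 11 converts back into the alkylidene with loss of ethylene. The closest known reaction types are the enantioselective ring-opening/cross-metathesis of strained meso cycloalkenes, the enantioselective ring-opening/ring-closing metathesis of meso cyclopentenes with tethered alkenes, and the achiral ring-rearrangement metathesis of 3,5-disubstituted cyclopentenes; not yet shown is the intermolecular opening of a weakly strained cyclopentene with two allylic acetoxy groups under selection of enantiotopic carbons and its capture by an enone. The cyclopentenone ring is closed by ring-closing metathesis of a 1,6-related alkylidene and alkene through a ruthenacyclobutane, giving a five-membered carbocycle. No stereocentre is made or broken: C1, C5 and C1' keep the relative configuration locked in the meso ring, and their absolute configuration is decided by the chiral N-heterocyclic carbene, which has to place ruthenium on the alkene carbon next to the (R)-configured acetoxy carbon (the future C5) and the chain on the one next to the (S)-configured carbon (the future C1'); if opening is reversible the same ligand decides in the ring closure that follows. The step needs selection between enantiotopic alkene carbons (ligand), ring closure in preference to oligomerisation (the acryloyl group sits on the carbon flanked by both possible carbene sites, so either opening finds it at five-ring distance, while the two acetoxy arms can only re-form 10), and E geometry at C2'=C3' (thermodynamic preference of cross-metathesis). Excess 11 keeps ruthenium as the alkylidene and not the methylidene, and an earlier cross-metathesis of 11 at the acryloyl terminus does no harm because the substituted enone still accepts the ring closure and gives the same product. Loss of ethylene and the gain of a conjugated ring drive the opening, and the electron-poor, hindered alkenes of 12 re-enter metathesis only slowly.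

Step 9
Reactants: 12 (4R,5S)-4-acetoxy-5-[(1S,2E)-1-acetoxypentadec-2-en-1-yl]-5-hydroxycyclopent-2-en-1-one
Product: 13 4-acetoxy-5-[(1S,2E)-1-acetoxypentadec-2-en-1-yl]-5-hydroxy-3-(phenylsulfanyl)cyclopentan-1-one (C4, C5 and C1' as in 12; phenylsulfanyl trans to the 4-acetoxy group)
Conditions: PhSH, Et3N (cat.), CH2Cl2, 0 °C
Reagents that add atoms: thiophenol, Sc1ccccc1
Why: Thia-Michael addition; only the enone is an acceptor, the thiolate enters anti to the neighbouring acetoxy group, and the quaternary C5 blocks the enolisation that would expel the acetate, so the ring alkene is safely masked for the reduction.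

Step 10
Reactants: 13 4-acetoxy-5-[(1S,2E)-1-acetoxypentadec-2-en-1-yl]-5-hydroxy-3-(phenylsulfanyl)cyclopentan-1-one
Product: 14 4-acetoxy-5-[(1S)-1-acetoxypentadecyl]-5-hydroxy-3-(phenylsulfanyl)cyclopentan-1-one (configuration as in 13)
Conditions: 2-nitrobenzenesulfonyl hydrazide (excess, in portions), Et3N, CH2Cl2, 23 °C
Reagents that add atoms: none
Why: Diimide, formed in the flask, transfers two hydrogens in a concerted syn fashion to the only remaining alkene; ketone, esters and sulfide are inert, and, unlike hydrogenation over palladium, the method neither cleaves the allylic acetate nor is poisoned by sulfur.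

Step 11
Reactants: 14 4-acetoxy-5-[(1S)-1-acetoxypentadecyl]-5-hydroxy-3-(phenylsulfanyl)cyclopentan-1-one
Product: 16 (4R,5S)-4-acetoxy-5-[(1S)-1-acetoxypentadecyl]-5-hydroxycyclopent-2-en-1-one (target), via sulfoxide 15 (not isolated)
Conditions: mCPBA (1 equiv), CH2Cl2, −78 °C; then Et3N, −78 to 23 °C
Reagents that add atoms: 3-chloroperoxybenzoic acid (mCPBA), O=C(OO)c1cccc(Cl)c1 (its oxygen is carried only by 15 and leaves again in the elimination)
Why: Sulfide oxidation followed by β-elimination of the β-keto sulfoxide; the hydrogens on C2 next to the carbonyl are the acidic ones, so elimination restores the conjugated C2=C3 bond and not an enol acetate, under conditions too mild to move the acetates.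

## Compound list

1 | 6,6-dimethylfulvene [5-(propan-2-ylidene)cyclopenta-1,3-diene] | CC(C)=C1C=CC=C1 | starting material
2 | 7-(propan-2-ylidene)-2,3-dioxabicyclo[2.2.1]hept-5-ene (meso endoperoxide) | CC(C)=C1[C@@H]2C=C[C@H]1OO2 | intermediate (not isolated)
3 | (1R,3S)-2-(propan-2-ylidene)cyclopent-4-ene-1,3-diol (meso, cis) | CC(C)=C1[C@@H](O)C=C[C@H]1O | intermediate
4 | (1R,3S)-1,3-bis(tert-butyldimethylsilyloxy)-2-(propan-2-ylidene)cyclopent-4-ene (meso) | CC(C)=C1[C@@H](O[Si](C)(C)C(C)(C)C)C=C[C@H]1O[Si](C)(C)C(C)(C)C | intermediate
5 | (2R,5S)-2,5-bis(tert-butyldimethylsilyloxy)cyclopent-3-en-1-one (meso, cis) | O=C1[C@@H](O[Si](C)(C)C(C)(C)C)C=C[C@H]1O[Si](C)(C)C(C)(C)C | intermediate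
6 | methoxyallene (1-methoxypropa-1,2-diene) | COC=C=C | starting material
7 | (1s,2R,5S)-2,5-bis(tert-butyldimethylsilyloxy)-1-(1-methoxypropa-1,2-dien-1-yl)cyclopent-3-en-1-ol (meso, hydroxyl cis to both silyloxy groups) | C=C=C(OC)[C@]1(O)[C@@H](O[Si](C)(C)C(C)(C)C)C=C[C@H]1O[Si](C)(C)C(C)(C)C | intermediate
8 | (1R,2s,3S)-2-(1-methoxypropa-1,2-dien-1-yl)cyclopent-4-ene-1,2,3-triol (meso, all-cis) | C=C=C(OC)[C@]1(O)[C@@H](O)C=C[C@H]1O | intermediate
9 | (1R,2s,3S)-2-hydroxy-2-(1-methoxypropa-1,2-dien-1-yl)cyclopent-4-ene-1,3-diyl diacetate (meso, all-cis oxygens) | C=C=C(OC)[C@]1(O)[C@@H](OC(C)=O)C=C[C@H]1OC(C)=O | intermediate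
10 | (1R,2s,3S)-2-hydroxy-2-(prop-2-enoyl)cyclopent-4-ene-1,3-diyl diacetate (meso, hydroxyl cis to both acetoxy groups, acryloyl trans) | C=CC(=O)[C@]1(O)[C@@H](OC(C)=O)C=C[C@H]1OC(C)=O | intermediate (key-step precursor)
11 | tetradec-1-ene | C=CCCCCCCCCCCCC | starting material
12 | (4R,5S)-4-acetoxy-5-[(1S,2E)-1-acetoxypentadec-2-en-1-yl]-5-hydroxycyclopent-2-en-1-one | CCCCCCCCCCCC/C=C/[C@H](OC(C)=O)[C@@]1(O)C(=O)C=C[C@H]1OC(C)=O | intermediate (key-step product)
13 | 4-acetoxy-5-[(1S,2E)-1-acetoxypentadec-2-en-1-yl]-5-hydroxy-3-(phenylsulfanyl)cyclopentan-1-one (phenylsulfanyl trans to 4-acetoxy; other centres as in 12) | CCCCCCCCCCCC/C=C/[C@H](OC(C)=O)[C@@]1(O)C(=O)C[C@H](Sc2ccccc2)[C@H]1OC(C)=O | intermediate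
14 | 4-acetoxy-5-[(1S)-1-acetoxypentadecyl]-5-hydroxy-3-(phenylsulfanyl)cyclopentan-1-one (configuration as in 13) | CCCCCCCCCCCCCC[C@H](OC(C)=O)[C@@]1(O)C(=O)C[C@H](Sc2ccccc2)[C@H]1OC(C)=O | intermediate
15 | 4-acetoxy-5-[(1S)-1-acetoxypentadecyl]-5-hydroxy-3-(phenylsulfinyl)cyclopentan-1-one (both configurations at sulfur; carbon centres as in 14) | CCCCCCCCCCCCCC[C@H](OC(C)=O)[C@@]1(O)C(=O)C[C@H](S(=O)c2ccccc2)[C@H]1OC(C)=O | intermediate (not isolated)
16 | (4R,5S)-4-acetoxy-5-[(1S)-1-acetoxypentadecyl]-5-hydroxycyclopent-2-en-1-one (CNP0259741.2) | CCCCCCCCCCCCCC[C@H](OC(C)=O)[C@@]1(O)C(=O)C=C[C@H]1OC(C)=O | target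

## Step count and least certain steps

Total step count: 11. Longest linear sequence: 11 steps (1 to 16); 6 and 11 are purchased and enter in steps 4 and 8.

Step 8 (key step, proposed new method). The most likely failure is that the ring is not opened at a useful rate: it is weakly strained, its alkene is flanked by two acetoxy-bearing carbons and a quaternary centre, and the alkylidene is diverted into self-metathesis of 11. Next in likelihood is poor discrimination between the enantiotopic alkene carbons, since ligands of this kind were developed for strained rings. The fallback uses known chemistry and sets out from 10. The ring rearrangement with cross-metathesis is run without asymmetric induction, using the achiral, more active complex RuCl2(H2IMes)(=CH-C6H4-2-OiPr) (H2IMes = 1,3-dimesitylimidazolidin-2-ylidene) and 11 in toluene at 60 to 80 °C, a cascade established for cyclopentenes carrying a tethered alkene. This gives 12 together with its mirror image, (4S,5R)-4-acetoxy-5-[(1R,2E)-1-acetoxypentadec-2-en-1-yl]-5-hydroxycyclopent-2-en-1-one F1. The two are separated by preparative chromatography on a chiral stationary phase (cellulose or amylose tris(3,5-dimethylphenylcarbamate)), and the route is rejoined at 12.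

Step 3. The most likely failure is loss of chemoselectivity, with ozone also attacking the ring alkene once the exocyclic one is consumed; the second risk is migration of the ring double bond of 5 into conjugation on work-up. The fallback sets out from 4 and separates selection from cleavage. mCPBA (NaHCO3, CH2Cl2, 0 °C) epoxidises the far more nucleophilic tetrasubstituted alkene to 4,7-bis(tert-butyldimethylsilyloxy)-2,2-dimethyl-1-oxaspiro[2.4]hept-5-ene F2 (epoxide oxygen anti to the silyloxy groups). H5IO6 in THF/Et2O at 0 °C then cleaves the epoxide to the ketone and acetone, and the route is rejoined at 5.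

Step 4. The most likely failure is proton transfer from the doubly activated α-carbon of 5 to the strongly basic lithium reagent instead of addition, with the ketone lost through its dienolate. A first adjustment would be transmetallation with CeCl3; the fallback changes the nucleophile class and sets out from 5.
- Ethynylmagnesium bromide (THF, −78 to 0 °C), a slim and far less basic nucleophile, adds anti to the silyloxy groups to give 1-ethynyl-2,5-bis(tert-butyldimethylsilyloxy)cyclopent-3-en-1-ol F3.
- TBAF gives 2-ethynylcyclopent-4-ene-1,2,3-triol F4.
- Ac2O/pyridine gives 2-ethynyl-2-hydroxycyclopent-4-ene-1,3-diyl diacetate F5.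
- Markovnikov hydration of the terminal alkyne (Ph3PAuNTf2 cat., aqueous dioxane) gives 2-acetyl-2-hydroxycyclopent-4-ene-1,3-diyl diacetate F6.
- Mannich-type methylenation of the methyl ketone (paraformaldehyde, N-methylanilinium trifluoroacetate, THF, reflux) gives the vinyl ketone, and the route is rejoined at 10.

Step 1. The most likely failure is thermal rearrangement of the endoperoxide before thiourea has reduced it, because the reduction is slow at the temperatures at which 2 is stable. The fallback sets out from 1. After the same photooxygenation, Et3N is added at −78 °C; this Kornblum–DeLaMare isomerisation of the peroxide is fast in the cold and gives racemic 4-hydroxy-5-(propan-2-ylidene)cyclopent-2-en-1-one F7. Luche reduction (NaBH4, CeCl3, MeOH, −78 °C) then delivers hydride anti to the hydroxyl and gives the cis diol, which is freed from any trans isomer by chromatography; the route is rejoined at 3.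

## Further compounds

F1 | step 8 | (4S,5R)-4-acetoxy-5-[(1R,2E)-1-acetoxypentadec-2-en-1-yl]-5-hydroxycyclopent-2-en-1-one (enantiomer of 12) | CCCCCCCCCCCC/C=C/[C@@H](OC(C)=O)[C@]1(O)C(=O)C=C[C@@H]1OC(C)=O
F2 | step 3 | 4,7-bis(tert-butyldimethylsilyloxy)-2,2-dimethyl-1-oxaspiro[2.4]hept-5-ene (meso, cis silyloxy groups, epoxide oxygen anti to them) | CC1(C)O[C@@]12[C@@H](O[Si](C)(C)C(C)(C)C)C=C[C@H]2O[Si](C)(C)C(C)(C)C
F3 | step 4 | 1-ethynyl-2,5-bis(tert-butyldimethylsilyloxy)cyclopent-3-en-1-ol (meso, hydroxyl cis to both silyloxy groups) | C#C[C@]1(O)[C@@H](O[Si](C)(C)C(C)(C)C)C=C[C@H]1O[Si](C)(C)C(C)(C)C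
F4 | step 4 | 2-ethynylcyclopent-4-ene-1,2,3-triol (meso, all-cis) | C#C[C@]1(O)[C@@H](O)C=C[C@H]1O
F5 | step 4 | 2-ethynyl-2-hydroxycyclopent-4-ene-1,3-diyl diacetate (meso, all-cis oxygens) | C#C[C@]1(O)[C@@H](OC(C)=O)C=C[C@H]1OC(C)=O
F6 | step 4 | 2-acetyl-2-hydroxycyclopent-4-ene-1,3-diyl diacetate (meso, all-cis oxygens) | CC(=O)[C@]1(O)[C@@H](OC(C)=O)C=C[C@H]1OC(C)=O
F7 | step 1 | 4-hydroxy-5-(propan-2-ylidene)cyclopent-2-en-1-one (racemic, one enantiomer drawn) | CC(C)=C1C(=O)C=C[C@H]1O
A1 | alternative 1 | 9-hydroxy-2,2-dimethyl-4-tetradecyl-1,3-dioxaspiro[4.4]nonan-6-one (configuration as in 16) | CCCCCCCCCCCCCC[C@@H]1OC(C)(C)O[C@@]12C(=O)CC[C@H]2O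
A2 | alternative 1 | 4-(1-hydroxycyclopropyl)-2,2-dimethyl-5-tetradecyl-1,3-dioxolane-4-carbaldehyde (configuration as in 16) | CCCCCCCCCCCCCC[C@@H]1OC(C)(C)O[C@@]1(C=O)C2(O)CC2
A3 | alternative 2 | 5-[(1S)-1-(tert-butyldimethylsilyloxy)pentadecyl]-4,5-dihydroxycyclopent-2-en-1-one (ring hydroxyls trans, configuration as in 16) | CCCCCCCCCCCCCC[C@H](O[Si](C)(C)C(C)(C)C)[C@@]1(O)C(=O)C=C[C@H]1O
A4 | alternative 2 | 2-[(1S)-1-(tert-butyldimethylsilyloxy)pentadecyl]-6-hydroxy-2H-pyran-3(6H)-one (mixture at C2 and C6) | CCCCCCCCCCCCCC[C@H](O[Si](C)(C)C(C)(C)C)C1OC(O)C=CC1=O
A5 | alternative 3 | 9-(tert-butyldimethylsilyloxy)-2,2-dimethyl-4-tetradecyl-1,3-dioxaspiro[4.4]non-7-en-6-one (configuration as in 16) | CCCCCCCCCCCCCC[C@@H]1OC(C)(C)O[C@@]12C(=O)C=C[C@H]2O[Si](C)(C)C(C)(C)C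
A6 | alternative 3 | 4-[1-(tert-butyldimethylsilyloxy)prop-2-yn-1-yl]-2,2-dimethyl-5-tetradecyl-1,3-dioxolane-4-carbaldehyde (configuration as in 16) | CCCCCCCCCCCCCC[C@@H]1OC(C)(C)O[C@]1(C=O)[C@H](O[Si](C)(C)C(C)(C)C)C#C
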